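**Plan** (ring A = benzo ring of the chromanone, ring C = its pyranone, ring B = aryl group on C2, ring D = dimethylpyran fused to ring B)
1. Retrosynthesis: the C7 phenol is masked as a silyl ether and the C4 ketone is taken back to a C4 methyl ether; ring C is then cut at O1–C2 and C3–C4.
2. Enabling feature: O1 and C4 sit on the adjacent ring A carbons C8a and C4a, so O1–C8a–C4a–C4 is a latent ortho-quinone methide of a salicylaldehyde and C3–C2 is the vinyl group of a ring B styrene; ring C is their hetero-Diels–Alder adduct.
3. The styrene is cut at its vinyl C=C (Wittig), ring D at its O–CMe2 and aryl–CH= bonds (propargyl ether, Claisen cascade), and the prenyl group at its aryl–CH2 bond.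
4. Forward: prenyl onto ring B, ring D closed, vinyl group installed; ring A aldehyde silylated separately; ring C closed last by the [4+2]; then C4 OMe to OH to C=O and desilylation.
5. Stereochemistry: C2 (R) is set in the cycloaddition by the chiral phosphoric acid; C4 is a temporary centre erased by oxidation; every later step is non-basic so that C2 is kept.

Key step: step 6

Assumption: the sense of induction of the binaphthyl phosphoric acid cannot be predicted with certainty for this substrate pair; the (R)-acid is written and taken to give the 2R series, and the (S)-acid would be used if the opposite sense were found.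

**Step 1**
Reactants: 1 2,4-dihydroxybenzaldehyde
Product: 2 2-hydroxy-4-(triisopropylsilyloxy)benzaldehyde
Conditions: TIPSCl (1.05 equiv), imidazole, CH2Cl2, 0 °C to rt
Reagents that add atoms: chlorotriisopropylsilane, CC(C)[Si](Cl)(C(C)C)C(C)C
Why: Selective O-silylation of a phenol, in which the 4-hydroxyl is the more acidic and the only one not locked in a hydrogen bond to the aldehyde, so the bulky silyl chloride should leave the 2-hydroxyl free.

**Step 2**
Reactants: 3 4-hydroxybenzaldehyde; 4 1-bromo-3-methylbut-2-ene
Product: 5 4-hydroxy-3-(3-methylbut-2-enyl)benzaldehyde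
Conditions: KOH, H2O, rt
Reagents that add atoms: none
Why: Ortho C-alkylation of a phenoxide, a known direct C-prenylation in which water solvates the phenoxide oxygen so that the allylic bromide is attacked by the ortho carbon (para is blocked by the formyl group), the O-prenyl ether and doubly prenylated material being removed by chromatography.

**Step 3**
Reactants: 5 4-hydroxy-3-(3-methylbut-2-enyl)benzaldehyde; 6 3-chloro-3-methylbut-1-yne
Product: 7 4-(2-methylbut-3-yn-2-yloxy)-3-(3-methylbut-2-enyl)benzaldehyde
Conditions: DBU, CuCl2 (1 mol%), MeCN, 0 °C to rt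
Reagents that add atoms: none
Why: Copper-catalysed O-propargylation of a phenol with a tertiary propargylic chloride, the usual entry to aryl 1,1-dimethylpropargyl ethers, in which the copper acetylide ionises to an allenylidene-type electrophile that the phenoxide captures at the tertiary carbon, so no SN2 reaction at a tertiary centre is needed.

**Step 4**
Reactants: 7 4-(2-methylbut-3-yn-2-yloxy)-3-(3-methylbut-2-enyl)benzaldehyde
Product: 9 2,2-dimethyl-8-(3-methylbut-2-enyl)-2H-chromene-6-carbaldehyde, via ortho-allenylphenol 8 (not isolated)
Conditions: PhNEt2, 190 °C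
Reagents that add atoms: none
Why: Thermal aromatic propargyl Claisen rearrangement to the only free ortho position gives allenylphenol 8, which should close ring D by 1,5-hydrogen shift and oxa-6π electrocyclisation; rearrangement to the prenyl-bearing ortho carbon cannot rearomatise and reverts, so one regioisomer is expected.

**Step 5**
Reactants: 9 2,2-dimethyl-8-(3-methylbut-2-enyl)-2H-chromene-6-carbaldehyde
Product: 10 6-ethenyl-2,2-dimethyl-8-(3-methylbut-2-enyl)-2H-chromene
Conditions: Ph3PCH3Br, KOtBu, THF, 0 °C to rt
Reagents that add atoms: methyltriphenylphosphonium bromide, C[P+](c1ccccc1)(c1ccccc1)c1ccccc1.[Br-]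
Why: Wittig methylenation of an aromatic aldehyde with the non-stabilised ylide, to which the chromene and prenyl alkenes are inert; the electron-rich styrene is used promptly to avoid polymerisation.

**Step 6**
Reactants: 2 2-hydroxy-4-(triisopropylsilyloxy)benzaldehyde; 10 6-ethenyl-2,2-dimethyl-8-(3-methylbut-2-enyl)-2H-chromene; 11 trimethyl orthoformate
Product: 14 (2R,4R)-4-methoxy-2-[2,2-dimethyl-8-(3-methylbut-2-enyl)-2H-chromen-6-yl]-7-(triisopropylsilyloxy)chroman, via dimethyl acetal 12 (not isolated), via methoxy ortho-quinone methide 13 (not isolated)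
Conditions: (R)-3,3'-bis(2,4,6-triisopropylphenyl)-1,1'-binaphthyl-2,2'-diyl hydrogen phosphate (10 mol%), 5 Å MS, PhMe, 0 °C to rt
Reagents that add atoms: none
Why: Proposed new method: the phosphoric acid should first catalyse acetalisation of 2 by 11 to give 12 and then expel methanol to form the 4-methoxy ortho-quinone methide 13 (in effect its O-protonated oxocarbenium form), which remains hydrogen-bonded or ion-paired to the chiral phosphate through the phenol oxygen and is stabilised by the silyloxy group para to C4a. The CH2 terminus of styrene 10, made nucleophilic by the ring D oxygen para to the vinyl group, should bond to C4 while the phenol oxygen closes on the developing benzylic cation at C2, an asynchronous inverse-electron-demand oxa-[4+2] cycloaddition that forms C3–C4 and O1–C2 and closes ring C as a six-membered oxacycle in one intermolecular cycloaddition event. The closest known reactions are the achiral acid-promoted coupling of salicylaldehydes, orthoformates and styrenes to 2,4-cis-4-alkoxy-2-arylchromans and the chiral-phosphoric-acid-catalysed cycloadditions of ortho-quinone methides generated from ortho-hydroxybenzyl alcohols; what is untested is enantiocontrol in the intermolecular styrene case with this oxocarbenium-type quinone methide. C2 is set by the catalyst, whose 2,4,6-triisopropylphenyl groups leave one face of the bound quinone methide open, and C4 follows from C2 through the endo transition state of the E-configured methoxymethylidene unit to give the 2,4-cis (2R,4R) isomer, although only C2 matters since C4 is later oxidised. The step needs site selectivity for the vinyl group over the chromene and prenyl alkenes, which should follow from its unhindered terminal CH2 and the para-alkoxybenzyl cation it generates, whereas C3 of ring D is shielded by the adjacent gem-dimethyl carbon and the prenyl alkene is not conjugated. With C4 carried as a methyl ether and not as a carbonyl, the new C2–O1 bond has no enolate pathway for β-elimination, which is why the stereocentre should survive the step.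

**Step 7**
Reactants: 14 (2R,4R)-4-methoxy-2-[2,2-dimethyl-8-(3-methylbut-2-enyl)-2H-chromen-6-yl]-7-(triisopropylsilyloxy)chroman
Product: 15 (2R,4RS)-2-[2,2-dimethyl-8-(3-methylbut-2-enyl)-2H-chromen-6-yl]-7-(triisopropylsilyloxy)chroman-4-ol (C4 epimer mixture)
Conditions: TsOH·H2O (10 mol%), THF–H2O (4:1), rt
Reagents that add atoms: water, O
Why: SN1 solvolysis of a secondary benzylic methyl ether, in which protonation of the C4 methoxy group gives a cation stabilised by the para silyloxy group that water captures, while the far less basic C2–O1 aryl ether stays closed so that C2 keeps its configuration and the C4 epimer mixture is of no consequence.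

**Step 8**
Reactants: 15 (2R,4RS)-2-[2,2-dimethyl-8-(3-methylbut-2-enyl)-2H-chromen-6-yl]-7-(triisopropylsilyloxy)chroman-4-ol
Product: 16 (2R)-2-[2,2-dimethyl-8-(3-methylbut-2-enyl)-2H-chromen-6-yl]-7-(triisopropylsilyloxy)chroman-4-one
Conditions: Dess–Martin periodinane, pyridine, CH2Cl2, 0 °C to rt
Reagents that add atoms: none
Why: Dess–Martin oxidation of a secondary benzylic alcohol, both C4 epimers converging on the ketone under buffered non-basic conditions that leave the alkenes and the silyl ether untouched and do not enolise the new flavanone, so C2 should not be lost through ring opening.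

**Step 9**
Reactants: 16 (2R)-2-[2,2-dimethyl-8-(3-methylbut-2-enyl)-2H-chromen-6-yl]-7-(triisopropylsilyloxy)chroman-4-one
Product: 17 (2R)-7-hydroxy-2-[2,2-dimethyl-8-(3-methylbut-2-enyl)-2H-chromen-6-yl]chroman-4-one
Conditions: Bu4NF, AcOH (1:1), THF, 0 °C
Reagents that add atoms: none
Why: Fluoride cleavage of an aryl silyl ether, fast here because the departing phenoxide is para to the ketone, with acetic acid keeping the medium non-basic so that the flavanone should not open to the chalcone by retro-oxa-Michael reaction and C2 stays R.

**Compound list**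
1 | 2,4-dihydroxybenzaldehyde | O=Cc1ccc(O)cc1O | starting material
2 | 2-hydroxy-4-(triisopropylsilyloxy)benzaldehyde | O=Cc1ccc(O[Si](C(C)C)(C(C)C)C(C)C)cc1O | intermediate
3 | 4-hydroxybenzaldehyde | O=Cc1ccc(O)cc1 | starting material
4 | 1-bromo-3-methylbut-2-ene | CC(C)=CCBr | starting material
5 | 4-hydroxy-3-(3-methylbut-2-enyl)benzaldehyde | CC(C)=CCc1cc(C=O)ccc1O | intermediate
6 | 3-chloro-3-methylbut-1-yne | C#CC(C)(C)Cl | starting material
7 | 4-(2-methylbut-3-yn-2-yloxy)-3-(3-methylbut-2-enyl)benzaldehyde | CC(C)=CCc1cc(C=O)ccc1OC(C)(C)C#C | intermediate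
8 | 4-hydroxy-3-(3-methylbuta-1,2-dienyl)-5-(3-methylbut-2-enyl)benzaldehyde (not isolated) | CC(C)=CCc1cc(C=O)cc(C=C=C(C)C)c1O | intermediate
9 | 2,2-dimethyl-8-(3-methylbut-2-enyl)-2H-chromene-6-carbaldehyde | CC(C)=CCc1cc(C=O)cc2c1OC(C)(C)C=C2 | intermediate
10 | 6-ethenyl-2,2-dimethyl-8-(3-methylbut-2-enyl)-2H-chromene | CC(C)=CCc1cc(C=C)cc2c1OC(C)(C)C=C2 | intermediate
11 | trimethyl orthoformate | COC(OC)OC | starting material
12 | 2-(dimethoxymethyl)-5-(triisopropylsilyloxy)phenol (not isolated) | COC(OC)c1ccc(O[Si](C(C)C)(C(C)C)C(C)C)cc1O | intermediate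
13 | (6E)-6-(methoxymethylidene)-3-(triisopropylsilyloxy)cyclohexa-2,4-dien-1-one, methoxy group anti to the ring carbonyl (not isolated) | CO/C=C1/C(=O)C=C(O[Si](C(C)C)(C(C)C)C(C)C)C=C1 | intermediate
14 | (2R,4R)-4-methoxy-2-[2,2-dimethyl-8-(3-methylbut-2-enyl)-2H-chromen-6-yl]-7-(triisopropylsilyloxy)chroman (2,4-cis) | CC(C)=CCc1cc([C@H]2C[C@@H](OC)c3ccc(O[Si](C(C)C)(C(C)C)C(C)C)cc3O2)cc2c1OC(C)(C)C=C2 | intermediate
15 | (2R,4RS)-2-[2,2-dimethyl-8-(3-methylbut-2-enyl)-2H-chromen-6-yl]-7-(triisopropylsilyloxy)chroman-4-ol (2R fixed, C4 epimer mixture) | CC(C)=CCc1cc([C@H]2CC(O)c3ccc(O[Si](C(C)C)(C(C)C)C(C)C)cc3O2)cc2c1OC(C)(C)C=C2 | intermediate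
16 | (2R)-2-[2,2-dimethyl-8-(3-methylbut-2-enyl)-2H-chromen-6-yl]-7-(triisopropylsilyloxy)chroman-4-one | CC(C)=CCc1cc([C@H]2CC(=O)c3ccc(O[Si](C(C)C)(C(C)C)C(C)C)cc3O2)cc2c1OC(C)(C)C=C2 | intermediate
17 | (2R)-7-hydroxy-2-[2,2-dimethyl-8-(3-methylbut-2-enyl)-2H-chromen-6-yl]chroman-4-one, ent-abyssinone III | CC(C)=CCc1cc([C@H]2CC(=O)c3ccc(O)cc3O2)cc2c1OC(C)(C)C=C2 | target

**Count**
Total steps: 9. Longest linear sequence: 8 steps (steps 2 to 9, from 4-hydroxybenzaldehyde); the ring A branch is steps 1 and 6 to 9.

**Steps most likely to fail**

Step 6. The weak acid may ionise the acetal only slowly, and facial discrimination in an open intermolecular transition state may be poor. The oxocarbenium ion may also be intercepted by the chromene or prenyl alkene, and reversible acid opening of the O1–C2 benzylic ether could erode the enantiomeric purity. The fallback uses known chemistry and sets out from aldehyde 9. Commercial methyl 2,4-dihydroxybenzoate is silylated (TIPSCl, imidazole) to methyl 2-hydroxy-4-(triisopropylsilyloxy)benzoate F1. Crossed Claisen condensation of F1 with excess lithium enolate of tert-butyl acetate (LiN(iPr)2, THF, −78 °C to rt) gives tert-butyl 3-[2-hydroxy-4-(triisopropylsilyloxy)phenyl]-3-oxopropanoate F2. Knoevenagel condensation of F2 with 9 (piperidine, AcOH, molecular sieves, toluene) gives tert-butyl 2-[2-hydroxy-4-(triisopropylsilyloxy)benzoyl]-3-[2,2-dimethyl-8-(3-methylbut-2-enyl)-2H-chromen-6-yl]prop-2-enoate F3. A cinchona-alkaloid-derived bifunctional thiourea (the quinine or quinidine series chosen for 2R) then catalyses the enantioselective intramolecular oxa-Michael addition of the phenol to give tert-butyl (2R)-2-[2,2-dimethyl-8-(3-methylbut-2-enyl)-2H-chromen-6-yl]-4-oxo-7-(triisopropylsilyloxy)chroman-3-carboxylate F4. TsOH in toluene at 80 °C cleaves the tert-butyl ester and decarboxylates, and the route is rejoined at 16, with steps 5 to 8 bypassed.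

Step 7. The C4 cation may lose a C3 proton to give the flav-3-ene instead of being captured by water, or the exchange may be so slow that forcing conditions endanger the silyl ether and the C2–O1 bond. The fallback sets out from 14 and replaces solvolysis by oxidation. DDQ in CH2Cl2 with pH 7 buffer at 0 °C should abstract hydride from C4, which is benzylic, α to the methoxy group and para to the silyloxy group, and water hydrolyses the resulting oxocarbenium ion to the ketone. The route is rejoined at 16 without passing through 15, and no compound outside the list is made (entry F0).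

Step 2. The ambident phenoxide may be alkylated mainly on oxygen or twice on carbon, leaving little of the mono-ortho-prenyl phenol. The fallback sets out from 3, which is iodinated ortho to the hydroxyl (N-iodosuccinimide, AcOH) to give 4-hydroxy-3-iodobenzaldehyde F5. Stille coupling of F5 with tributyl(3-methylbut-2-enyl)stannane (Pd(PPh3)4, DMF, 90 °C) forms the aryl–CH2 bond at the unsubstituted allyl terminus, and the route is rejoined at 5.

**Further compounds**
F1 | step 6 | methyl 2-hydroxy-4-(triisopropylsilyloxy)benzoate | COC(=O)c1ccc(O[Si](C(C)C)(C(C)C)C(C)C)cc1O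
F2 | step 6 | tert-butyl 3-[2-hydroxy-4-(triisopropylsilyloxy)phenyl]-3-oxopropanoate | CC(C)(C)OC(=O)CC(=O)c1ccc(O[Si](C(C)C)(C(C)C)C(C)C)cc1O
F3 | step 6 | tert-butyl 2-[2-hydroxy-4-(triisopropylsilyloxy)benzoyl]-3-[2,2-dimethyl-8-(3-methylbut-2-enyl)-2H-chromen-6-yl]prop-2-enoate (alkene geometry not defined) | CC(C)=CCc1cc(C=C(C(=O)OC(C)(C)C)C(=O)c3ccc(O[Si](C(C)C)(C(C)C)C(C)C)cc3O)cc2c1OC(C)(C)C=C2
F4 | step 6 | tert-butyl (2R)-2-[2,2-dimethyl-8-(3-methylbut-2-enyl)-2H-chromen-6-yl]-4-oxo-7-(triisopropylsilyloxy)chroman-3-carboxylate (C3 epimerisable) | CC(C)=CCc1cc([C@H]2C(C(=O)OC(C)(C)C)C(=O)c3ccc(O[Si](C(C)C)(C(C)C)C(C)C)cc3O2)cc2c1OC(C)(C)C=C2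
F0 | step 7 | none | none
F5 | step 2 | 4-hydroxy-3-iodobenzaldehyde | O=Cc1ccc(O)c(I)c1
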